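**Retrosynthetic overview**
1. The target comes from BBr3 O-demethylation of its di-O-methyl ether, which comes from acid cyclodehydration of a biaryl bis(1-aryl-5-phenylpentane-1,3-dione).
2. Key disconnection: the C2–C3 bond of each chromone, made by a twofold intermolecular crossed Claisen condensation of a 2,2'-diacetyl-3,3'-dihydroxybiphenyl with ethyl 3-phenylpropanoate.
3. The diacetylbiphenyl comes from chelation-controlled BCl3 demethylation of the Suzuki–Miyaura product of a 2-bromo-3,6-dimethoxyacetophenone and a 2-acetyl-3,4-dimethoxyphenylboronate.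
4. Both acetophenones come from ortho-lithiation/formylation, MeMgBr addition and oxidation of 2-bromo-1,4-dimethoxybenzene and 4-bromo-1,2-dimethoxybenzene.
5. Ring order: both benzene rings are bought; the biaryl bond is made first; the two 4-pyranone rings are closed together in the penultimate step.

Assumption: the SMILES has no stereodescriptor and the molecule has no stereocentre; the hindered 5,5'-biaryl axis is unspecified, so the route makes the compound as drawn without controlling the axis.

**Route**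

Step 1
Reactants: 1 2-bromo-1,4-dimethoxybenzene
Product: 3 2-bromo-3,6-dimethoxybenzaldehyde, via (2-bromo-3,6-dimethoxyphenyl)lithium 2 (not isolated)
Conditions: LiN(i-Pr)2 (1.2 equiv), THF, −78 °C, 1 h; then DMF (2 equiv), −78 °C → 0 °C; then H2O
Reagents that add atoms: N,N-dimethylformamide, CN(C)C=O
Why: The amide base removes the most acidic ring proton, the one flanked by Br and OMe, without Br/Li exchange (directed ortho-metalation), and the aryllithium is formylated by DMF.

Step 2
Reactants: 3 2-bromo-3,6-dimethoxybenzaldehyde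
Product: 4 1-(2-bromo-3,6-dimethoxyphenyl)ethan-1-ol (racemic)
Conditions: MeMgBr (1.3 equiv), THF, 0 °C → rt; then H2O
Reagents that add atoms: methylmagnesium bromide, C[Mg]Br
Why: Grignard addition to the non-enolisable aldehyde is fast and leaves the aryl bromide alone; the new carbinol centre is racemic and is removed in step 3.

Step 3
Reactants: 4 1-(2-bromo-3,6-dimethoxyphenyl)ethan-1-ol
Product: 5 1-(2-bromo-3,6-dimethoxyphenyl)ethan-1-one
Conditions: Dess–Martin periodinane (1.2 equiv), CH2Cl2, rt
Reagents that add atoms: none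
Why: Dess–Martin oxidation of a secondary benzylic alcohol to the ketone is mild and does not touch the aryl bromide or the methyl ethers.

Step 4
Reactants: 6 4-bromo-1,2-dimethoxybenzene
Product: 8 6-bromo-2,3-dimethoxybenzaldehyde, via (6-bromo-2,3-dimethoxyphenyl)lithium 7 (not isolated)
Conditions: LiN(i-Pr)2 (1.2 equiv), THF, −78 °C, 1 h; then DMF (2 equiv), −78 °C → 0 °C; then H2O
Reagents that add atoms: N,N-dimethylformamide, CN(C)C=O
Why: The proton at C3, flanked by OMe and Br, is again the most acidic, so directed ortho-metalation followed by DMF formylation gives the 1,2,3,4-tetrasubstituted arene.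

Step 5
Reactants: 8 6-bromo-2,3-dimethoxybenzaldehyde
Product: 9 1-(6-bromo-2,3-dimethoxyphenyl)ethan-1-ol (racemic)
Conditions: MeMgBr (1.3 equiv), THF, 0 °C → rt; then H2O
Reagents that add atoms: methylmagnesium bromide, C[Mg]Br
Why: Grignard addition to the aldehyde; the racemic carbinol centre is removed in step 6.

Step 6
Reactants: 9 1-(6-bromo-2,3-dimethoxyphenyl)ethan-1-ol
Product: 10 1-(6-bromo-2,3-dimethoxyphenyl)ethan-1-one
Conditions: Dess–Martin periodinane (1.2 equiv), CH2Cl2, rt
Reagents that add atoms: none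
Why: Dess–Martin oxidation of the secondary benzylic alcohol gives the aryl methyl ketone cleanly.

Step 7
Reactants: 10 1-(6-bromo-2,3-dimethoxyphenyl)ethan-1-one
Product: 11 1-[2,3-dimethoxy-6-(4,4,5,5-tetramethyl-1,3,2-dioxaborolan-2-yl)phenyl]ethan-1-one
Conditions: B2pin2 (1.3 equiv), Pd(dppf)Cl2 (5 mol %), KOAc (3 equiv), 1,4-dioxane, 90 °C
Reagents that add atoms: bis(pinacolato)diboron, CC1(C)OB(OC1(C)C)B1OC(C)(C)C(C)(C)O1
Why: Miyaura borylation works well on ortho-acyl aryl bromides because oxidative addition to zerovalent palladium is fast, and KOAc is too weak a base to enolise the ketone.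

Step 8
Reactants: 5 1-(2-bromo-3,6-dimethoxyphenyl)ethan-1-one; 11 1-[2,3-dimethoxy-6-(4,4,5,5-tetramethyl-1,3,2-dioxaborolan-2-yl)phenyl]ethan-1-one
Product: 12 1,1'-(3,3',4',6-tetramethoxy[1,1'-biphenyl]-2,2'-diyl)di(ethan-1-one)
Conditions: Pd(OAc)2 (5 mol %), SPhos (10 mol %), K3PO4 (3 equiv), toluene/H2O 10:1, 90 °C
Reagents that add atoms: none
Why: Suzuki–Miyaura coupling with a bulky biaryl dialkylphosphine ligand handles this tri-ortho-substituted biaryl, with the less hindered partner carrying boron and the acyl-activated bromide as electrophile.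

Step 9
Reactants: 12 1,1'-(3,3',4',6-tetramethoxy[1,1'-biphenyl]-2,2'-diyl)di(ethan-1-one)
Product: 13 1,1'-(3,3'-dihydroxy-4',6-dimethoxy[1,1'-biphenyl]-2,2'-diyl)di(ethan-1-one)
Conditions: BCl3 (1 M in CH2Cl2, 3 equiv), CH2Cl2, −78 °C → 0 °C; then H2O
Reagents that add atoms: none
Why: BCl3 bound to each ketone oxygen cleaves only the methyl ether ortho to that carbonyl through a six-membered chelate (chelation-controlled ether cleavage), leaving the 6- and 4'-methoxy groups in place.

Step 10
Reactants: 13 1,1'-(3,3'-dihydroxy-4',6-dimethoxy[1,1'-biphenyl]-2,2'-diyl)di(ethan-1-one); 14 ethyl 3-phenylpropanoate (two molecules incorporated, 4 equiv used)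
Product: 16 1,1'-(3,3'-dihydroxy-4',6-dimethoxy[1,1'-biphenyl]-2,2'-diyl)bis(5-phenylpentane-1,3-dione), via tetralithium bis(enolate)bis(phenolate) 15 (not isolated)
Conditions: LiN(SiMe3)2 (8 equiv), THF, −78 °C → −10 °C; then 14, −78 °C → rt; then 1 M HCl
Reagents that add atoms: none
Why: Excess base converts both o-hydroxyacetophenone units fully into phenolate/enolate dianions, so no free ketone is left for ketone–ketone aldol, and each methyl-ketone enolate C-acylates the ester in an intermolecular crossed Claisen condensation driven by the stable 1,3-diketonate.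

Step 11
Reactants: 16 1,1'-(3,3'-dihydroxy-4',6-dimethoxy[1,1'-biphenyl]-2,2'-diyl)bis(5-phenylpentane-1,3-dione)
Product: 17 6-methoxy-5-[8-methoxy-4-oxo-2-(2-phenylethyl)-4H-chromen-5-yl]-2-(2-phenylethyl)-4H-chromen-4-one
Conditions: conc. HCl (cat.), AcOH, 90 °C, 1 h
Reagents that add atoms: none
Why: Each ortho-phenol adds to the distal diketone carbonyl and the hemiketal loses water (acid-catalysed cyclodehydration to the chromone); the phenol next to the biaryl bond is still a methyl ether and cannot compete.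

Step 12
Reactants: 17 6-methoxy-5-[8-methoxy-4-oxo-2-(2-phenylethyl)-4H-chromen-5-yl]-2-(2-phenylethyl)-4H-chromen-4-one
Product: 18 6-hydroxy-5-[8-hydroxy-4-oxo-2-(2-phenylethyl)-4H-chromen-5-yl]-2-(2-phenylethyl)-4H-chromen-4-one (target)
Conditions: BBr3 (8 equiv), CH2Cl2, −78 °C → rt; then H2O
Reagents that add atoms: none
Why: BBr3 cleaves aryl methyl ethers (Lewis-acid demethylation) and chromones tolerate it; the excess allows for complexation to the two pyranone carbonyls.

**Compound list**
1 | 2-bromo-1,4-dimethoxybenzene | COc1ccc(OC)c(Br)c1 | starting material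
2 | (2-bromo-3,6-dimethoxyphenyl)lithium | [Li]c1c(Br)c(OC)ccc1OC | intermediate (not isolated)
3 | 2-bromo-3,6-dimethoxybenzaldehyde | O=Cc1c(Br)c(OC)ccc1OC | intermediate
4 | 1-(2-bromo-3,6-dimethoxyphenyl)ethan-1-ol, racemic | CC(O)c1c(Br)c(OC)ccc1OC | intermediate
5 | 1-(2-bromo-3,6-dimethoxyphenyl)ethan-1-one | CC(=O)c1c(Br)c(OC)ccc1OC | intermediate
6 | 4-bromo-1,2-dimethoxybenzene | COc1ccc(Br)cc1OC | starting material
7 | (6-bromo-2,3-dimethoxyphenyl)lithium | [Li]c1c(Br)ccc(OC)c1OC | intermediate (not isolated)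
8 | 6-bromo-2,3-dimethoxybenzaldehyde | O=Cc1c(Br)ccc(OC)c1OC | intermediate
9 | 1-(6-bromo-2,3-dimethoxyphenyl)ethan-1-ol, racemic | CC(O)c1c(Br)ccc(OC)c1OC | intermediate
10 | 1-(6-bromo-2,3-dimethoxyphenyl)ethan-1-one | CC(=O)c1c(Br)ccc(OC)c1OC | intermediate
11 | 1-[2,3-dimethoxy-6-(4,4,5,5-tetramethyl-1,3,2-dioxaborolan-2-yl)phenyl]ethan-1-one | CC(=O)c1c(B2OC(C)(C)C(C)(C)O2)ccc(OC)c1OC | intermediate
12 | 1,1'-(3,3',4',6-tetramethoxy[1,1'-biphenyl]-2,2'-diyl)di(ethan-1-one) | CC(=O)c1c(-c2ccc(OC)c(OC)c2C(C)=O)c(OC)ccc1OC | intermediate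
13 | 1,1'-(3,3'-dihydroxy-4',6-dimethoxy[1,1'-biphenyl]-2,2'-diyl)di(ethan-1-one) | CC(=O)c1c(-c2ccc(OC)c(O)c2C(C)=O)c(OC)ccc1O | intermediate
14 | ethyl 3-phenylpropanoate | CCOC(=O)CCc1ccccc1 | starting material
15 | tetralithium bis(enolate)bis(phenolate) of 13 | C=C(O[Li])c1c(-c2ccc(OC)c(O[Li])c2C(=C)O[Li])c(OC)ccc1O[Li] | intermediate (not isolated)
16 | 1,1'-(3,3'-dihydroxy-4',6-dimethoxy[1,1'-biphenyl]-2,2'-diyl)bis(5-phenylpentane-1,3-dione) | O=C(CCc1ccccc1)CC(=O)c1c(-c2ccc(OC)c(O)c2C(=O)CC(=O)CCc2ccccc2)c(OC)ccc1O | intermediate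
17 | 6-methoxy-5-[8-methoxy-4-oxo-2-(2-phenylethyl)-4H-chromen-5-yl]-2-(2-phenylethyl)-4H-chromen-4-one | O=c1cc(CCc2ccccc2)oc2ccc(OC)c(-c3ccc(OC)c4oc(CCc5ccccc5)cc(=O)c34)c12 | intermediate
18 | 6-hydroxy-5-[8-hydroxy-4-oxo-2-(2-phenylethyl)-4H-chromen-5-yl]-2-(2-phenylethyl)-4H-chromen-4-one (no stereocentre; axis unspecified) | O=c1cc(CCc2ccccc2)oc2ccc(O)c(-c3ccc(O)c4oc(CCc5ccccc5)cc(=O)c34)c12 | target

**Totals**
Total step count: 12.
Longest linear sequence: 9 steps (6 → 8 → 9 → 10 → 11 → 12 → 13 → 16 → 17 → 18).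

**Steps most likely to fail, with fallbacks**

Step 8 (Suzuki–Miyaura). The biaryl is tri-ortho-substituted, the ortho-acyl boronate can protodeboronate, and hot aqueous base could start an aldol reaction between the two acetyl groups of the product. Fallback: set out from bromoketone 10 and stannylate it (Me3SnSnMe3, Pd(PPh3)4, toluene, 110 °C) to 1-[2,3-dimethoxy-6-(trimethylstannyl)phenyl]ethan-1-one F1. Couple F1 with bromoketone 5 in a Stille reaction without water or boron (Pd(PPh3)4, CuI, CsF, DMF, 50 °C). This comes back to the route at 12.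

Step 9 (selective double demethylation). Both ortho-methoxy groups must fall while the 4'-methoxy group next to the new catechol oxygen must stay; over- or under-reaction gives mixtures. Fallback: set out from 12 and skip the selective cleavage. Run the twofold Claisen condensation on the tetramethyl ether with 14 (LiN(SiMe3)2, THF, −78 °C → rt; only two enolates, no phenolates) to give 1,1'-(3,3',4',6-tetramethoxy[1,1'-biphenyl]-2,2'-diyl)bis(5-phenylpentane-1,3-dione) F2. Heat F2 in 48 % HBr/AcOH at reflux, which cleaves all four methyl ethers and closes both pyranone rings under thermodynamic control. This comes back to the route at 18.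

Step 10 (twofold Claisen condensation). Two hindered, doubly ortho-substituted acetyl groups must each be acylated on a polyanion; ester self-condensation or incomplete second acylation would lower the yield. Fallback: set out from 13 and O-acylate both phenols with 3-phenylpropanoyl chloride (pyridine, CH2Cl2, 0 °C → rt) to (2,2'-diacetyl-4',6-dimethoxy[1,1'-biphenyl]-3,3'-diyl) bis(3-phenylpropanoate) F3. Treat F3 with KOt-Bu in THF (0 °C → rt) so that each acyl group moves from oxygen to the neighbouring enolate carbon (Baker–Venkataraman rearrangement). This comes back to the route at 16.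

**Further compounds**
F1 | step 8 | 1-[2,3-dimethoxy-6-(trimethylstannyl)phenyl]ethan-1-one | CC(=O)c1c([Sn](C)(C)C)ccc(OC)c1OC
F2 | step 9 | 1,1'-(3,3',4',6-tetramethoxy[1,1'-biphenyl]-2,2'-diyl)bis(5-phenylpentane-1,3-dione) | O=C(CCc1ccccc1)CC(=O)c1c(-c2ccc(OC)c(OC)c2C(=O)CC(=O)CCc2ccccc2)c(OC)ccc1OC
F3 | step 10 | (2,2'-diacetyl-4',6-dimethoxy[1,1'-biphenyl]-3,3'-diyl) bis(3-phenylpropanoate) | CC(=O)c1c(-c2ccc(OC)c(OC(=O)CCc3ccccc3)c2C(C)=O)c(OC)ccc1OC(=O)CCc1ccccc1
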